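The cyclohexane ring of the target (C3a, C4–C7, C7a; octahydroindene numbering) carries the C6 hydroxyl and the C3a–C3 bond cis and 1,4 to each other. It is therefore a bicyclo[2.2.2]octan-2-one in disguise, with C2–C3 as the bridge and C2 as the ketone carbon. A [4+2] cycloaddition of the 2-silyloxycyclohexa-1,3-diene 8 (trans ethynyl and isopropyl groups) with vinyltriphenylphosphonium bromide, an allene equivalent, forms C3a–C4 and C5–C6 in one operation. Baeyer–Villiger oxidation turns the bridge into the C6 oxygen, Wittig methylenation gives the 4-methylidene, allylic oxidation and Mitsunobu inversion install the angelate, and a nickel-catalysed alkylative ynal cyclisation closes the cyclopentane with the (Z)-ethylidene.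

Key step: step 4

Remarks:
- Assumption: the (S)-oxazaborolidinium catalyst is taken to give the (1R,6S) adduct 3; should the sense of induction be the opposite, the (R)-catalyst is used.
- Assumption: diene 2 is treated as purchasable (otherwise one step from but-3-en-2-one, TIPSOTf and Et3N).

Step 1
Reactants: 1 (2E)-4-methylpent-2-enal; 2 2-[(triisopropylsilyl)oxy]buta-1,3-diene
Product: 3 (1R,6S)-6-(propan-2-yl)-4-[(triisopropylsilyl)oxy]cyclohex-3-ene-1-carbaldehyde
Conditions: (S)-1-(2-methylphenyl)-3,3-diphenyltetrahydro-1H,3H-pyrrolo[1,2-c][1,3,2]oxazaborole (20 mol %), HN(SO2CF3)2 (20 mol %), CH2Cl2, −78 °C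
Reagents that add atoms: none
Why: Enantioselective Diels–Alder reaction under Corey's cationic oxazaborolidine catalysis, in which the silyloxy group places the formyl carbon para to itself, the E geometry of 1 becomes the trans relation of formyl and isopropyl, and the catalyst shields one face of the bound enal so that both centres should arise as (1R,6S).

Step 2
Reactants: 3
Product: 4 triisopropyl{[(4R,5S)-4-ethynyl-5-(propan-2-yl)cyclohex-1-en-1-yl]oxy}silane
Conditions: MeC(O)C(N2)P(O)(OMe)2, K2CO3, MeOH, 0 → 25 °C
Reagents that add atoms: dimethyl (1-diazo-2-oxopropyl)phosphonate, COP(=O)(OC)C(=[N+]=[N-])C(C)=O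
Why: Seyferth–Gilbert homologation in the Ohira–Bestmann form should convert the formyl group into the terminal alkyne without touching the silyl enol ether, and the α-centre is safe because the trans-diequatorial arrangement is also the thermodynamic one.

Step 3
Reactants: 4
Product: 6 (4R,5S)-4-ethynyl-5-(propan-2-yl)cyclohex-2-en-1-one, via α-phenylselanyl ketone 5 (not isolated)
Conditions: PhSeCl, CH2Cl2, −78 °C; then H2O2 (30% aq.), pyridine, 0 → 25 °C
Reagents that add atoms: none
Why: Selenenylation of the silyl enol ether at its nucleophilic carbon followed by oxidation and syn selenoxide elimination (Reich–Sharpless enone synthesis) should place the double bond on the side fixed by the enol ether, and no stereocentre is involved.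

Step 4
Reactants: 6; 7 ethenyl(triphenyl)phosphonium bromide
Product: 10 [(1R,4R,5S,6S)-6-ethynyl-8-oxo-5-(propan-2-yl)bicyclo[2.2.2]octan-2-yl]triphenylphosphonium tetrafluoroborate (epimers at C2), via silyl dienol ether 8 (not isolated), via cycloadduct silyl enol ether 9 (not isolated)
Conditions: LiN(CHMe2)2, THF, −78 °C; TBSOTf, −78 → 0 °C; then 7, MeCN, 70 °C; then 1 M aq. HCl, THF, 25 °C; aq. NaBF4 wash
Reagents that add atoms: sodium tetrafluoroborate, [Na+].F[B-](F)(F)F
Why: The electron-rich 2-silyloxy-1,3-diene 8 and the cationic dienophile 7 should combine in a [4+2] cycloaddition (at the polar limit a Mukaiyama–Michael addition followed by conjugate addition of the ylide), and the closest known reaction type is the Diels–Alder reaction of vinyltriphenylphosphonium bromide, used as an allene equivalent, with 1,3-dienes. Both six-membered rings of the bicyclo[2.2.2]octene close in the same suprafacial, boat-type cycloaddition: the carbocycle that becomes the cyclohexane of 20 and the temporary ring that contains the enol ether bridge. The silyl enol ether CH carbon is the nucleophilic diene terminus and bonds to the CH2 end of 7, so the phosphonio-bearing carbon ends next to the ethynyl-bearing arm. The two bridgehead centres are set by approach of 7 to the diene face anti to the isopropyl group, which sits next to the nucleophilic terminus, and syn to the slim ethynyl group. The phosphonio-bearing centre is not controlled and need not be, because it becomes sp2 in step 6. The step therefore needs only regio- and face selectivity, both supplied by the substrate; the acid then hydrolyses the enol ether and NaBF4 removes bromide, which the peracid of step 5 would oxidise.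

Step 5
Reactants: 10
Product: 11 [(1R,5R,6S,7S)-6-ethynyl-3-oxo-7-(propan-2-yl)-2-oxabicyclo[3.2.2]nonan-9-yl]triphenylphosphonium tetrafluoroborate (epimers at C9)
Conditions: m-CPBA, CH2Cl2, 25 °C
Reagents that add atoms: 3-chloroperbenzoic acid, OOC(=O)c1cccc(Cl)c1
Why: In this Baeyer–Villiger oxidation the secondary bridgehead carbon should migrate in preference to the CH2 group and with retention, so the ketone bridge becomes the future carbinol oxygen on the face syn to isopropyl while phosphonium and alkyne are inert to the peracid.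

Step 6
Reactants: 11
Product: 13 (1R,5R,6R,7S)-6-ethynyl-9-methylidene-7-(propan-2-yl)-2-oxabicyclo[3.2.2]nonan-3-one, via phosphonium ylide 12 (not isolated)
Conditions: KN(SiMe3)2, THF, −78 → 0 °C; then CH2O (gas, from paraformaldehyde), −78 → 25 °C
Reagents that add atoms: formaldehyde, C=O
Why: Wittig methylenation of the non-stabilised ylide, formed from the more acidic phosphonium C–H in preference to the lactone α-CH2, should give the exocyclic methylidene and erase the uncontrolled centre.

Step 7
Reactants: 13
Product: 14 (1S,5R,6R,7S,8R)-6-ethynyl-8-hydroxy-9-methylidene-7-(propan-2-yl)-2-oxabicyclo[3.2.2]nonan-3-one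
Conditions: SeO2 (0.5 equiv), Me3COOH (3 equiv), CH2Cl2, 25 °C
Reagents that add atoms: selenium dioxide, O=[Se]=O; tert-butyl hydroperoxide, CC(C)(C)OO
Why: SeO2 allylic hydroxylation (ene reaction, then [2,3]-sigmatropic shift) can use only the CH2 group beside the methylidene carbon because the other allylic carbon is a bridgehead, and oxygen should arrive on the open face next to the ring oxygen, the other face being screened by the ethynyl group and the C–H of the isopropyl-bearing carbon, to give the (8R)-alcohol.

Step 8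
Reactants: 14; 15 (2Z)-2-methylbut-2-enoic acid (angelic acid)
Product: 16 (1S,5R,6R,7S,8S)-6-ethynyl-9-methylidene-3-oxo-7-(propan-2-yl)-2-oxabicyclo[3.2.2]nonan-8-yl (2Z)-2-methylbut-2-enoate
Conditions: PPh3, DIAD, toluene, 0 → 25 °C
Reagents that add atoms: none
Why: Mitsunobu esterification should displace the activated allylic hydroxyl by angelate in an SN2 reaction with inversion, giving the (8S)-ester trans to the ring oxygen, with β-elimination blocked by the bridgehead and the neutral conditions sparing the Z double bond.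

Step 9
Reactants: 16
Product: 18 (1S,2S,3S,4R,5R)-4-ethynyl-2-hydroxy-6-methylidene-5-(2-oxoethyl)-3-(propan-2-yl)cyclohexyl (2Z)-2-methylbut-2-enoate, via bridged lactol 17 (not isolated)
Conditions: (Me2CHCH2)2AlH (1.1 equiv), CH2Cl2, −78 °C; then aq. Rochelle salt
Reagents that add atoms: none
Why: Half-reduction of a lactone to the lactol, in which the saturated seven-membered lactone should react much faster than the hindered, conjugated angelate, and on work-up the lactol opens to the chair hydroxy aldehyde because the trans-diaxial oxygens cannot stay bridged without a boat.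

Step 10
Reactants: 18
Product: 19 (1Z,2S,3aR,5S,6S,7S,7aR)-1-ethylidene-2,6-dihydroxy-4-methylidene-7-(propan-2-yl)octahydro-1H-inden-5-yl (2Z)-2-methylbut-2-enoate
Conditions: Ni(cod)2 (bis(cycloocta-1,5-diene)nickel, zerovalent nickel, 10 mol %), Me2Zn (3.5 equiv), THF, 0 °C
Reagents that add atoms: dimethylzinc, C[Zn]C
Why: Montgomery nickel-catalysed alkylative cyclisation of the ynal (oxidative cyclisation to an oxanickelacycle, methyl transfer from zinc, reductive elimination) should close the cyclopentanol between the two equatorial arms, which fixes the trans ring fusion, deliver CH3 cis to the carbinol carbon to give the (Z)-ethylidene, and give the (2S)-alcohol because the oxygen lies near the plane of the forming alkene while the ring pucker imposed by the trans fusion turns the carbinol hydrogen to the opposite face.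

Step 11
Reactants: 19
Product: 20 (1Z,2S,3aR,5S,6S,7S,7aR)-2-(acetyloxy)-1-ethylidene-6-hydroxy-4-methylidene-7-(propan-2-yl)octahydro-1H-inden-5-yl (2Z)-2-methylbut-2-enoate (target)
Conditions: Ac2O (1.2 equiv), pyridine, DMAP (5 mol %), CH2Cl2, 0 °C
Reagents that add atoms: acetic anhydride, CC(=O)OC(C)=O
Why: Acyl transfer should acetylate the open allylic cyclopentanol with retention, while the axial hydroxyl flanked by the isopropyl- and angelate-bearing carbons stays free and the trans-diaxial angelate cannot migrate.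

Compound list
1 | (2E)-4-methylpent-2-enal | CC(C)/C=C/C=O | starting material
2 | 2-[(triisopropylsilyl)oxy]buta-1,3-diene | C=CC(=C)O[Si](C(C)C)(C(C)C)C(C)C | starting material
3 | (1R,6S)-6-(propan-2-yl)-4-[(triisopropylsilyl)oxy]cyclohex-3-ene-1-carbaldehyde | O=C[C@H]1[C@H](C(C)C)CC(O[Si](C(C)C)(C(C)C)C(C)C)=CC1 | intermediate
4 | triisopropyl{[(4R,5S)-4-ethynyl-5-(propan-2-yl)cyclohex-1-en-1-yl]oxy}silane | C#C[C@H]1[C@H](C(C)C)CC(O[Si](C(C)C)(C(C)C)C(C)C)=CC1 | intermediate
5 | (4R,5S)-4-ethynyl-2-(phenylselanyl)-5-(propan-2-yl)cyclohexan-1-one, C2 epimers (not isolated) | C#C[C@H]1[C@H](C(C)C)CC(=O)C([Se]c2ccccc2)C1 | intermediate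
6 | (4R,5S)-4-ethynyl-5-(propan-2-yl)cyclohex-2-en-1-one | C#C[C@H]1[C@H](C(C)C)CC(=O)C=C1 | intermediate
7 | ethenyl(triphenyl)phosphonium bromide | C=C[P+](c1ccccc1)(c1ccccc1)c1ccccc1.[Br-] | starting material
8 | tert-butyl{[(3S,4R)-4-ethynyl-3-(propan-2-yl)cyclohexa-1,5-dien-1-yl]oxy}dimethylsilane (not isolated) | C#C[C@H]1[C@H](C(C)C)C=C(O[Si](C)(C)C(C)(C)C)C=C1 | intermediate
9 | [(1S,4R,5S,6S)-8-{[tert-butyl(dimethyl)silyl]oxy}-6-ethynyl-5-(propan-2-yl)bicyclo[2.2.2]oct-7-en-2-yl]triphenylphosphonium bromide, C2 epimers (not isolated) | c1ccccc1[P+](c1ccccc1)(c1ccccc1)C1[C@@H]2C=C(O[Si](C)(C)C(C)(C)C)[C@H](C1)[C@@H](C(C)C)[C@@H]2C#C.[Br-] | intermediate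
10 | [(1R,4R,5S,6S)-6-ethynyl-8-oxo-5-(propan-2-yl)bicyclo[2.2.2]octan-2-yl]triphenylphosphonium tetrafluoroborate, C2 epimers | c1ccccc1[P+](c1ccccc1)(c1ccccc1)C1[C@@H]2CC(=O)[C@H](C1)[C@@H](C(C)C)[C@@H]2C#C.F[B-](F)(F)F | intermediate
11 | [(1R,5R,6S,7S)-6-ethynyl-3-oxo-7-(propan-2-yl)-2-oxabicyclo[3.2.2]nonan-9-yl]triphenylphosphonium tetrafluoroborate, C9 epimers | c1ccccc1[P+](c1ccccc1)(c1ccccc1)C1[C@@H]2CC(=O)O[C@H](C1)[C@@H](C(C)C)[C@@H]2C#C.F[B-](F)(F)F | intermediate
12 | triphenylphosphonium ylide of 11 (not isolated) | c1ccccc1P(c1ccccc1)(c1ccccc1)=C1[C@@H]2CC(=O)O[C@H](C1)[C@@H](C(C)C)[C@@H]2C#C | intermediate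
13 | (1R,5R,6R,7S)-6-ethynyl-9-methylidene-7-(propan-2-yl)-2-oxabicyclo[3.2.2]nonan-3-one | C=C1[C@@H]2CC(=O)O[C@H](C1)[C@@H](C(C)C)[C@@H]2C#C | intermediate
14 | (1S,5R,6R,7S,8R)-6-ethynyl-8-hydroxy-9-methylidene-7-(propan-2-yl)-2-oxabicyclo[3.2.2]nonan-3-one | C=C1[C@@H]2CC(=O)O[C@H]([C@@H]1O)[C@@H](C(C)C)[C@@H]2C#C | intermediate
15 | (2Z)-2-methylbut-2-enoic acid (angelic acid) | C/C=C(C)\C(=O)O | starting material
16 | (1S,5R,6R,7S,8S)-6-ethynyl-9-methylidene-3-oxo-7-(propan-2-yl)-2-oxabicyclo[3.2.2]nonan-8-yl (2Z)-2-methylbut-2-enoate | C=C1[C@@H]2CC(=O)O[C@H]([C@H]1OC(=O)/C(C)=C\C)[C@@H](C(C)C)[C@@H]2C#C | intermediate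
17 | (1S,5R,6R,7S,8S)-6-ethynyl-3-hydroxy-9-methylidene-7-(propan-2-yl)-2-oxabicyclo[3.2.2]nonan-8-yl (2Z)-2-methylbut-2-enoate, C3 anomers (not isolated) | C=C1[C@@H]2CC(O)O[C@H]([C@H]1OC(=O)/C(C)=C\C)[C@@H](C(C)C)[C@@H]2C#C | intermediate
18 | (1S,2S,3S,4R,5R)-4-ethynyl-2-hydroxy-6-methylidene-5-(2-oxoethyl)-3-(propan-2-yl)cyclohexyl (2Z)-2-methylbut-2-enoate | C=C1[C@H](CC=O)[C@@H](C#C)[C@H](C(C)C)[C@H](O)[C@H]1OC(=O)/C(C)=C\C | intermediate
19 | (1Z,2S,3aR,5S,6S,7S,7aR)-1-ethylidene-2,6-dihydroxy-4-methylidene-7-(propan-2-yl)octahydro-1H-inden-5-yl (2Z)-2-methylbut-2-enoate | C=C1[C@@H]2C[C@H](O)/C(=C\C)[C@H]2[C@H](C(C)C)[C@H](O)[C@H]1OC(=O)/C(C)=C\C | intermediate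
20 | (1Z,2S,3aR,5S,6S,7S,7aR)-2-(acetyloxy)-1-ethylidene-6-hydroxy-4-methylidene-7-(propan-2-yl)octahydro-1H-inden-5-yl (2Z)-2-methylbut-2-enoate | C=C1[C@@H]2C[C@H](OC(C)=O)/C(=C\C)[C@H]2[C@H](C(C)C)[C@H](O)[C@H]1OC(=O)/C(C)=C\C | target

Total step count: 11. Longest linear sequence: 11 steps (1 and 2 to 20).

Steps most likely to fail

Step 4 (key step). The cycloaddition may stall, because 7 is only a moderate dienophile and bromide can slowly strip silicon from 8 at 70 °C; enone 6 would then be returned, or only the open Michael adduct would form. The fallback sets out from 6 and uses the same diene 8 with nitroethylene (freshly made from 2-nitroethanol and phthalic anhydride), a much stronger ketene-equivalent dienophile with the same regiochemical bias, in CH2Cl2 at −20 → 25 °C. This should give the nitro cycloadduct silyl enol ether F1, which aqueous HCl hydrolyses to the nitro ketone F2. Baeyer–Villiger oxidation with m-CPBA should give the nitro lactone F3, and a Nef reaction (NaOMe, then TiCl3 with NH4OAc buffer) the keto lactone F4. Wittig methylenation of F4 with Ph3P=CH2 comes back to the route at 13.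

Step 8. The carboxylate may attack the methylidene terminus instead of the hindered carbinol carbon (SN2' displacement with allylic shift), or the angelate may isomerise to the tiglate. The fallback sets out from 14 and inverts the centre by oxidation and reduction. Dess–Martin periodinane should give the α-methylene ketone F5. Luche reduction (NaBH4, CeCl3·7H2O, MeOH, −78 °C) should deliver hydride on the open face next to the ring oxygen and give the epimeric alcohol F6. Acylation of F6 with retention, using (2Z)-2-methylbut-2-enoic anhydride (from 15 and N,N'-dicyclohexylcarbodiimide) and LiN(SiMe3)2 in THF at −78 → 0 °C, comes back to the route at 16.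

Step 10. Face selection at the new carbinol carbon may be poor or reversed, because only the ring pucker differentiates the two oxanickelacycles. The fallback sets out from 18 and accepts the epimeric diol F7 from the same cyclisation. A Mitsunobu reaction of F7 with acetic acid (PPh3, DIAD, THF, 0 °C) should invert the unhindered allylic cyclopentanol and leave the hindered axial hydroxyl alone. It installs the acetate in the same operation and comes back to the route at 20, replacing step 11.

Further compounds
F1 | step 4 | nitro cycloadduct silyl enol ether (NO2 in place of the phosphonio group of 9; not isolated) | [O-][N+](=O)C1[C@@H]2C=C(O[Si](C)(C)C(C)(C)C)[C@H](C1)[C@@H](C(C)C)[C@@H]2C#C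
F2 | step 4 | nitro ketone (NO2 in place of the phosphonio group of 10) | [O-][N+](=O)C1[C@@H]2CC(=O)[C@H](C1)[C@@H](C(C)C)[C@@H]2C#C
F3 | step 4 | nitro lactone (NO2 in place of the phosphonio group of 11) | [O-][N+](=O)C1[C@@H]2CC(=O)O[C@H](C1)[C@@H](C(C)C)[C@@H]2C#C
F4 | step 4 | (1R,5R,6S,7S)-6-ethynyl-7-(propan-2-yl)-2-oxabicyclo[3.2.2]nonane-3,9-dione | O=C1[C@@H]2CC(=O)O[C@H](C1)[C@@H](C(C)C)[C@@H]2C#C
F5 | step 8 | (1S,5R,6R,7S)-6-ethynyl-9-methylidene-7-(propan-2-yl)-2-oxabicyclo[3.2.2]nonane-3,8-dione | C=C1[C@@H]2CC(=O)O[C@H](C1=O)[C@@H](C(C)C)[C@@H]2C#C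
F6 | step 8 | (1S,5R,6R,7S,8S)-6-ethynyl-8-hydroxy-9-methylidene-7-(propan-2-yl)-2-oxabicyclo[3.2.2]nonan-3-one (8-epimer of 14) | C=C1[C@@H]2CC(=O)O[C@H]([C@H]1O)[C@@H](C(C)C)[C@@H]2C#C
F7 | step 10 | (1Z,2R,3aR,5S,6S,7S,7aR)-1-ethylidene-2,6-dihydroxy-4-methylidene-7-(propan-2-yl)octahydro-1H-inden-5-yl (2Z)-2-methylbut-2-enoate (2-epimer of 19) | C=C1[C@@H]2C[C@@H](O)/C(=C\C)[C@H]2[C@H](C(C)C)[C@H](O)[C@H]1OC(=O)/C(C)=C\C
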